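All runs are calculated with constants of no real substance, noise included.

In the teal flask 48.1% of the starting material is left after 10.0 h, and we ask what that leftover says about the double product.

| flask | starting material | coupling partner | remark | time |
|---|---|---|---|---|
| teal | 30 mM | 30 mM | run made earlier |  |
| larch | 20 mM | 30.0 mM |  | 2.0 d |
| birch | 20 mM | 50.0 mM |  | 2.0 d |
| elm | 20 mM | 80.0 mM |  | 2.0 d |

- teal (time / h: double product / %, single product / %, starting material / %): 2.50: 2.8, 20.3, 70.7; 5.00: 5.1, 27.2, 58.9; 8.00: 8.6, 31.8, 52.6; 10.0: 9.1, 32.8, 48.1

(scatter of a reading: 0.5 percentage points)

1. final double product, as a percentage of the starting material charged, for each flask in turn (larch, birch, elm)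



Let a be the fraction of starting material left and d the fraction standing as double product. We picture two steps: starting material takes up coupling partner to give single product, and single product takes up a second one to give double product. The same coupling partner concentration then stands in both rates and divides out of their ratio, so on this picture d follows from a.

If the second rate constant is half the first, a selectivity factor of 0.5, integrating gives a plain result: √a + √d equals 1. We test this on the table row by row. The sum is 1.01, 0.993, 1.02, and in the last row 0.995. We carry this last root sum, R, forward as a reading.

R still needs a for each flask. Between 5.00 h and 10.0 h, teal's starting material falls with a first-order rate constant of 0.0405 /h. We treat the loss as pseudo-first-order and scale this constant with the charge of coupling partner, ignoring what is used up along the way. Over 2.0 d our reckoning gives a of 14.3%, 3.91% and 0.560% for larch, birch and elm. Squaring R − √a then gives d of 38.1%, 63.6% and 84.7%.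

The forecast, holding that “the reaction effectively stops well before 2 d”, gives 23%, 45% and 70%.

The flasks give 32.4%, 62.6% and 87.6% for larch, birch and elm.

    starting material + coupling partner → single product (k = 5.10 /M/h)
    coupling partner + other mono adduct → double product (k = 9.20 /M/h)
    coupling partner + single product → double product (k = 2.10 /M/h)
    coupling partner ⇌ dormant form (K = 0.920, k = 0.160 /h)
    starting material + coupling partner → other mono adduct (k = 2.00 /M/h)
    coupling partner → decomposed reagent (k = 0.0160 /h)

In larch our 38.1% stands above the result, and 17.8% of the starting material is left against our 14.3%, with 5.0% of the coupling partner's charge remaining. The larch amounts at 2.00 d give a root sum of 0.991, against teal's 0.995. In elm, where 12.3% single product stands beside the double product, the root sum is 0.964, and teal's 0.995 with elm's leftover of 0.0793% reckons 93.5% double product against the 87.6% that stands there.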